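**Numbering and assumption**

Atom numbering used throughout: ring C1(C7H2O)=C2–C3–C4–C5–C6(OH); side chain on C4: C8(=C14H2)–C9–C10=C11–C12(OH)(CH3)–C13H2O. In this numbering the target is (4S,6S,12R) with a 10E alkene. Compound numbers refer to the list after the steps.

Assumption: 2-methyl-2-vinyloxirane (1), (R)-4-benzyloxazolidin-2-one (4), acryloyl chloride (5), (S)-2-methylglycidol (14) and isobutyryl chloride (16) are purchased. Compound 1 is used as the racemate because its stereocentre is destroyed in step 1.

## Analysis of the target

The target has one carbocycle, a cyclohex-2-en-1-ol (C1–C6), with an isobutyryloxymethyl group (C7) on the alkene carbon C1, a free secondary allylic hydroxyl at C6 and a seven-carbon side chain on C4. The side chain is a skipped diene: a 1,1-disubstituted alkene C8=C14 on the ring, a doubly allylic methylene C9, an E-alkene C10=C11, and a tertiary allylic carbinol C12 whose neighbour C13 carries the second isobutyrate. There are three stereocentres: C4 (S) and C6 (S) are cis-1,3 across the ring methylene C5, and C12 (R) lies five bonds from C4 beyond two sp2 units, so the ring cannot influence it. Sensitive points are the two esters, each next to a free hydroxyl to which it can migrate (C7 to C6, C13 to C12), two ionisable allylic alcohols, and the C9 methylene, which can move into conjugation. The difficulties are the cis-1,3 relation with no neighbouring group to direct it, the remote independent centre C12, and the differentiation of four oxygens (two acylated primary, two free). The strategy rests on one feature: because the C6 hydroxyl and the C4 substituent are cis-1,3, a carboxyl placed at C8 can reach C6 as a five-membered lactone (bridge C8–O–C6 over C5, a 6-oxabicyclo[3.2.1]octane). Such a bridge can only form cis, so C4 alone dictates C6, and the carboxyl carbon later becomes the branching alkene carbon C8.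

## Retrosynthetic reasoning

**C7–O acyl bond.** Target 20 is cut at the C7 ester to triol monoester 19 and isobutyryl chloride 16. C7 is the only primary hydroxyl of 19, so steric control should suffice, and leaving this ester to the end keeps it away from the hydride and base steps.

**C7–O silyl bond.** Triol 19 comes from silyl ether 18. The silyl group on C7 is needed from the diene stage onward, because C7 must survive lactone reduction and homologation as a non-acyl oxygen.

**C8–C9 bond.** Compound 18 is cut between C8 and C9, with the C10=C11 alkene moved back to C9=C10, giving enynol 13 and homoallylic carbinol ester 17. This cut separates the ring stereocentres from C12, so each fragment carries its own chirality. The forward reaction, an alkene–alkyne coupling of the Alder-ene type, has to form the C8–C9 bond at the internal alkyne carbon and deliver the E alkene. It forms both side-chain alkenes at once without protecting the hydroxyls.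

**Side-chain fragment.** Ester 17 is cut at its acyl–oxygen bond to diol 15 and 16, and 15 at the C10–C11 bond to (S)-2-methylglycidol 14 and a vinyl nucleophile. C12 is thus taken from the chiral pool, and the quaternary centre is never a reaction site.

**C8≡C14 and the lactol.** The alkyne of 13 is traced to the aldehyde oxidation level at C8, which is lactol 12 and, one oxidation level higher, lactone 11. Opening the lactol in the homologation releases the C6 hydroxyl at the moment the bridge has done its work.

**C6–O bond and C1=C2 alkene (key disconnection).** Lactone 11 is traced through selenoxide 10 and selenolactone 9 to acid 8, whose alkene is C1=C6. The forward step must put oxygen on C6 cis to C8 and move the alkene to C1=C2. The bridge makes the first geometric, and the second follows from the direction of selenoxide elimination.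

**C4–C5 and C2–C3 bonds.** Acid 8 is cut off imide 7, and 7 is cut by a Diels–Alder disconnection into diene 3 and acrylimide 6. The para orientation places C7 on C1, and the auxiliary in 6 sets C4, the only stereocentre that has to be made by asymmetric induction.

**Building blocks.** Diene 3 comes from epoxide 1 by base-induced isomerisation through alkoxide 2 and silylation. Acrylimide 6 comes from auxiliary 4 and acryloyl chloride 5.

## Alternatives that were turned down

**Alternative 1:** Ring closure last, by cutting the C1–C6 bond.
- Key step: a nucleophilic phosphine adds to the enoate of the open-chain enoate aldehyde A1 (side chain in place, C12/C13 as acetonide), and the C1 enolate attacks the C6 aldehyde. This intramolecular Morita–Baylis–Hillman reaction gives cyclohexenol ester A2.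
- For: the ring, the C1=C2 alkene, the C6 carbinol and C7 (as ester carbon) arise in one step. After ester reduction and acetonide removal both primary hydroxyls could be acylated in one operation. On that point it is stronger than the chosen route, which acylates twice.
- Against: C6 forms in a reversible aldol step biased only by 1,3-induction from C4, so a cis/trans mixture must be expected. A1 needs C4 set in an open chain between two nearly identical CH2 arms. The aldehyde is enolisable, the enoate can dimerise under the phosphine (Rauhut–Currier), and the skipped diene must be carried through the whole linear assembly of A1.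
- Comparison: the chosen route replaces a statistical outcome at C6 by a geometric one and attaches the chain in one convergent step.

**Alternative 2:** C12 traced to the C11=C12 alkene of the (E)-2-methyl allylic alcohol A3 (ring oxygens silylated).
- Key step: Sharpless epoxidation with the L-(+)-tartrate system gives the (2S,3S)-epoxy alcohol A4. Opening at C11 by a selenide and selenoxide elimination toward C10 would then transpose it to the C10=C11 alkene and the C12 tertiary alcohol.
- For: face selection by the reagent is predictable for this alkene class, and either C12 epimer is available by changing the tartrate. In this it equals the chiral-pool solution and needs no enantiopure chain building block.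
- Against: it settles only C12, so C4 and C6 still need their own answer. A3 requires the chain to be grown linearly on the ring. The transposition adds two to three operations, and the basic selenide can trigger Payne rearrangement of the 2,3-epoxy alcohol, which would divert attack to C13. Three hydroxyl-differentiation steps remain afterwards.
- Comparison: the chosen route brings C12 in with 17 through one C–C coupling that also makes both side-chain alkenes.

**Alternative 3:** Ring from two achiral pieces, β-keto ester A5 and γ-oxo enoate A6.
- Key step: a diarylprolinol silyl ether catalyses the Michael addition (C4–C5 bond, C4 set), and acid closes the ring by aldol condensation (C1=C2) with loss of the tert-butyl ester, giving enone ester A7 (C6 as ketone, C8 as ester).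
- For: catalytic asymmetric induction from cheap materials without a stoichiometric auxiliary. In reagent economy it is stronger than the auxiliary-controlled cycloaddition used here.
- Against: A7 lacks C7, which must be added by α-hydroxymethylation of the enone. The C6 alcohol then comes from a 1,2-reduction whose cis selectivity rests on the conformational bias of a 5-substituted cyclohexenone, which is substrate control and not enforced. C4 in A7 is α to the ester and allylic to the enone system through C3, so basic steps risk double-bond migration into conjugation with the ester, which erases C4. The C8 ester still has to be reduced and homologated, so the step count up to 13 is about the same.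
- Comparison: the chosen route carries C7 in with the diene and fixes C6 by the lactone bridge, so it needs neither the extra C–C bond nor a diastereoselective reduction.

Key step: step 5

## Route

Step 1
Reactants: 1 2-methyl-2-vinyloxirane
Product: 3 tert-butyl(dimethyl)[(2-methylidenebut-3-en-1-yl)oxy]silane, via lithium alkoxide 2 (not isolated)
Conditions: i-Pr2NLi, THF, −78 → 0 °C; then TBSCl, DMPU, 0 °C → rt
Reagents that add atoms: tert-butyldimethylsilyl chloride, CC(C)(C)[Si](C)(C)Cl
Why: Lithium amide-mediated isomerisation of an epoxide to an allylic alcohol: syn β-elimination removes a methyl hydrogen and opens the tertiary C–O bond to give dienyl alkoxide 2, which is silylated in the same flask so that the volatile dienol is never handled. The stereocentre of 1 is destroyed, so no stereochemical issue arises.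

Step 2
Reactants: 4 (R)-4-benzyloxazolidin-2-one; 5 acryloyl chloride
Product: 6 (R)-3-acryloyl-4-benzyloxazolidin-2-one
Conditions: MeMgBr, THF, 0 °C; then 5, −78 → 0 °C
Reagents that add atoms: none
Why: N-Acylation of the bromomagnesium salt of the oxazolidinone, a standard way to prepare acrylimides while avoiding conjugate addition and polymerisation.

Step 3
Reactants: 3 tert-butyl(dimethyl)[(2-methylidenebut-3-en-1-yl)oxy]silane; 6 (R)-3-acryloyl-4-benzyloxazolidin-2-one
Product: 7 (R)-4-benzyl-3-[(S)-4-({[tert-butyl(dimethyl)silyl]oxy}methyl)cyclohex-3-ene-1-carbonyl]oxazolidin-2-one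
Conditions: Et2AlCl (1.4 equiv), CH2Cl2, −78 → −40 °C
Reagents that add atoms: none
Why: Lewis acid-promoted Diels–Alder reaction of the aluminium-chelated, s-cis N-acryloyl oxazolidinone; the 2-substituted diene reacts in the para sense (bonds C2–C3 and C4–C5), which places C7 on C1. The benzyl group shields one face of the chelate, so the diene adds to the Re face of the acrylimide α-carbon and C4 is set as S; the minor diastereomer and any meta isomer can be removed at this crystalline imide stage.

Step 4
Reactants: 7 (R)-4-benzyl-3-[(S)-4-({[tert-butyl(dimethyl)silyl]oxy}methyl)cyclohex-3-ene-1-carbonyl]oxazolidin-2-one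
Product: 8 (S)-4-({[tert-butyl(dimethyl)silyl]oxy}methyl)cyclohex-3-ene-1-carboxylic acid
Conditions: LiOH, H2O2, THF/H2O, 0 °C; then aq. Na2SO3; HCl to pH 3
Reagents that add atoms: hydrogen peroxide (reacting as LiOOH), OO
Why: Hydroperoxide cleavage of the N-acyl oxazolidinone at the exocyclic carbonyl; the reagent is weakly basic, so C4 should not epimerise, and auxiliary 4 is recovered.

Step 5
Reactants: 8 (S)-4-({[tert-butyl(dimethyl)silyl]oxy}methyl)cyclohex-3-ene-1-carboxylic acid
Product: 11 (1S,5S)-4-({[tert-butyl(dimethyl)silyl]oxy}methyl)-6-oxabicyclo[3.2.1]oct-3-en-7-one, via selenolactone 9 (not isolated), via selenoxide 10 (not isolated)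
Conditions: PhSeCl, K2CO3, CH2Cl2, −78 → −20 °C; then 30% H2O2, pyridine, 0 °C → rt
Reagents that add atoms: none
Why: PhSeCl adds reversibly to the C1=C6 alkene to give seleniranium ions on both faces; only the ion anti to the carboxylate is intercepted, the carboxylate (axial on C4 in the reacting half-chair) opening it at C6 in a 5-exo-trig, trans-diaxial attack that forms the C6–O bond and the γ-lactone ring of 9. The closest known reaction type is the phenylselenolactonisation (or iodolactonisation) of cyclohex-3-enecarboxylic acids to 6-oxabicyclo[3.2.1]octan-7-ones, followed by elimination to the allylic lactone. The new stereocentre C6 is controlled by C4 alone, since a five-membered lactone bridging over the single carbon C5 can only span cis positions, so oxygen arrives on the face that carries C8; the selenium-bearing centre C1 is transient. The step needs attack at C6 and not at the tertiary C1 (which would give the six-membered bicyclo[2.2.2] lactone through a boat); this is secured by the short reach of the axial carboxylate and by the CH2OSi group, which makes C1 electron-poorer and more hindered. H2O2 then oxidises selenium to selenoxide 10, which undergoes syn-elimination. Elimination toward C6 is excluded (bridgehead, oxygen-bearing) and toward C7 is disfavoured because selenoxides eliminate away from oxygen-bearing carbons, so the cis hydrogen on C2 is taken and the C1=C2 alkene results. K2CO3 takes up HCl and pyridine buffers the oxidation, so the silyl ether should survive.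

Step 6
Reactants: 11 (1S,5S)-4-({[tert-butyl(dimethyl)silyl]oxy}methyl)-6-oxabicyclo[3.2.1]oct-3-en-7-one
Product: 12 (1S,5S)-4-({[tert-butyl(dimethyl)silyl]oxy}methyl)-6-oxabicyclo[3.2.1]oct-3-en-7-ol (mixture at C7 of the bicycle)
Conditions: i-Bu2AlH (1.1 equiv), CH2Cl2, −78 °C; aq. potassium sodium tartrate
Reagents that add atoms: none
Why: Partial reduction of a γ-lactone to the lactol; the aluminium hemiacetal is stable at −78 °C, which prevents over-reduction, and no stereocentre of the ring is touched.

Step 7
Reactants: 12 (1S,5S)-4-({[tert-butyl(dimethyl)silyl]oxy}methyl)-6-oxabicyclo[3.2.1]oct-3-en-7-ol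
Product: 13 (1S,5S)-2-({[tert-butyl(dimethyl)silyl]oxy}methyl)-5-ethynylcyclohex-2-en-1-ol
Conditions: dimethyl (1-diazo-2-oxopropyl)phosphonate, K2CO3, MeOH, 0 °C → rt
Reagents that add atoms: dimethyl (1-diazo-2-oxopropyl)phosphonate, CC(=O)C(=[N+]=[N-])P(=O)(OC)OC
Why: Seyferth–Gilbert homologation in the Ohira–Bestmann variant: the lactol is in equilibrium with the C8 aldehyde, which is trapped by the diazomethylphosphonate anion generated in the flask; loss of N2 and a 1,2-shift give the terminal alkyne (C14 added) and free the C6 hydroxyl with its configuration unchanged.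

Step 8
Reactants: 14 (S)-2-methylglycidol
Product: 15 (R)-2-methylpent-4-ene-1,2-diol
Conditions: vinylmagnesium bromide (3 equiv), CuI (10 mol %), THF, −40 → 0 °C
Reagents that add atoms: vinylmagnesium bromide, C=C[Mg]Br
Why: Copper-catalysed Grignard opening of a 2,2-disubstituted epoxide at its CH2 terminus (SN2); the quaternary carbon is not a reaction site, so C12 is carried over from 14 (the descriptor changes from S to R only through the priority rules).

Step 9
Reactants: 15 (R)-2-methylpent-4-ene-1,2-diol; 16 isobutyryl chloride
Product: 17 (R)-2-hydroxy-2-methylpent-4-en-1-yl 2-methylpropanoate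
Conditions: 16 (1.05 equiv), 2,4,6-collidine, CH2Cl2, −40 → 0 °C
Reagents that add atoms: none
Why: Selective esterification of the primary hydroxyl; a tertiary alcohol does not react with an acyl chloride and a weak pyridine base at low temperature.

Step 10
Reactants: 13 (1S,5S)-2-({[tert-butyl(dimethyl)silyl]oxy}methyl)-5-ethynylcyclohex-2-en-1-ol; 17 (R)-2-hydroxy-2-methylpent-4-en-1-yl 2-methylpropanoate
Product: 18 (2R,3E)-6-[(1S,5S)-4-({[tert-butyl(dimethyl)silyl]oxy}methyl)-5-hydroxycyclohex-3-en-1-yl]-2-hydroxy-2-methylhepta-3,6-dien-1-yl 2-methylpropanoate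
Conditions: CpRu(MeCN)3PF6 (10 mol %), acetone, rt
Reagents that add atoms: none
Why: Ruthenium-catalysed alkene–alkyne coupling (formal Alder-ene reaction): oxidative cyclisation of the terminal alkyne and the monosubstituted alkene gives a ruthenacyclopentene in which C8 bonds to C9; β-hydride elimination of a C11 hydrogen and reductive elimination give the branched 1,4-diene with the C8=C14 alkene and the E C10=C11 alkene. Free hydroxyls, esters and silyl ethers are tolerated, and the trisubstituted ring alkene should not take part.

Step 11
Reactants: 18 (2R,3E)-6-[(1S,5S)-4-({[tert-butyl(dimethyl)silyl]oxy}methyl)-5-hydroxycyclohex-3-en-1-yl]-2-hydroxy-2-methylhepta-3,6-dien-1-yl 2-methylpropanoate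
Product: 19 (2R,3E)-2-hydroxy-6-[(1S,5S)-5-hydroxy-4-(hydroxymethyl)cyclohex-3-en-1-yl]-2-methylhepta-3,6-dien-1-yl 2-methylpropanoate
Conditions: HF·pyridine, pyridine, THF, 0 °C → rt
Reagents that add atoms: none
Why: Fluoride cleavage of the primary allylic silyl ether under buffered, mildly acidic conditions, which avoid the base-induced acyl migration from C13 to C12 and should leave the allylic alcohols intact.

Step 12
Reactants: 19 (2R,3E)-2-hydroxy-6-[(1S,5S)-5-hydroxy-4-(hydroxymethyl)cyclohex-3-en-1-yl]-2-methylhepta-3,6-dien-1-yl 2-methylpropanoate; 16 isobutyryl chloride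
Product: 20 (2R,3E)-2-hydroxy-6-[(1S,5S)-5-hydroxy-4-{[(2-methylpropanoyl)oxy]methyl}cyclohex-3-en-1-yl]-2-methylhepta-3,6-dien-1-yl 2-methylpropanoate (the target)
Conditions: 16 (1.05 equiv), 2,4,6-collidine, CH2Cl2, −78 → −30 °C
Reagents that add atoms: none
Why: Sterically controlled acylation: the primary allylic C7 hydroxyl should react with the branched acyl chloride well before the secondary C6 and the tertiary C12 hydroxyls at low temperature with a hindered pyridine base.

## Compound list

1 | 2-methyl-2-vinyloxirane (racemic) | CC1(C=C)CO1 | starting material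
2 | lithium 2-methylidenebut-3-en-1-olate | [Li+].[O-]CC(=C)C=C | intermediate
3 | tert-butyl(dimethyl)[(2-methylidenebut-3-en-1-yl)oxy]silane | C=CC(=C)CO[Si](C)(C)C(C)(C)C | intermediate
4 | (R)-4-benzyloxazolidin-2-one | O=C1N[C@H](Cc2ccccc2)CO1 | starting material
5 | acryloyl chloride | C=CC(=O)Cl | starting material
6 | (R)-3-acryloyl-4-benzyloxazolidin-2-one | C=CC(=O)N1[C@H](Cc2ccccc2)COC1=O | intermediate
7 | (R)-4-benzyl-3-[(S)-4-({[tert-butyl(dimethyl)silyl]oxy}methyl)cyclohex-3-ene-1-carbonyl]oxazolidin-2-one | O=C([C@H]1CCC(CO[Si](C)(C)C(C)(C)C)=CC1)N1[C@H](Cc2ccccc2)COC1=O | intermediate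
8 | (S)-4-({[tert-butyl(dimethyl)silyl]oxy}methyl)cyclohex-3-ene-1-carboxylic acid | OC(=O)[C@H]1CCC(CO[Si](C)(C)C(C)(C)C)=CC1 | intermediate
9 | (1S,4R,5S)-4-({[tert-butyl(dimethyl)silyl]oxy}methyl)-4-(phenylselanyl)-6-oxabicyclo[3.2.1]octan-7-one (selenium anti to the lactone oxygen) | O=C2[C@H]1CC[C@](CO[Si](C)(C)C(C)(C)C)([Se]c3ccccc3)[C@@H](O2)C1 | intermediate
10 | selenoxide of 9, 4-(benzeneseleninyl) lactone (mixture at selenium) | O=C2[C@H]1CC[C@](CO[Si](C)(C)C(C)(C)C)([Se](=O)c3ccccc3)[C@@H](O2)C1 | intermediate
11 | (1S,5S)-4-({[tert-butyl(dimethyl)silyl]oxy}methyl)-6-oxabicyclo[3.2.1]oct-3-en-7-one | O=C2[C@H]1CC=C(CO[Si](C)(C)C(C)(C)C)[C@@H](O2)C1 | intermediate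
12 | (1S,5S)-4-({[tert-butyl(dimethyl)silyl]oxy}methyl)-6-oxabicyclo[3.2.1]oct-3-en-7-ol (lactol, both epimers) | OC2[C@H]1CC=C(CO[Si](C)(C)C(C)(C)C)[C@@H](O2)C1 | intermediate
13 | (1S,5S)-2-({[tert-butyl(dimethyl)silyl]oxy}methyl)-5-ethynylcyclohex-2-en-1-ol | C#C[C@H]1CC=C(CO[Si](C)(C)C(C)(C)C)[C@@H](O)C1 | intermediate
14 | (S)-2-methylglycidol | OC[C@@]1(C)CO1 | starting material
15 | (R)-2-methylpent-4-ene-1,2-diol | C=CC[C@@](C)(O)CO | intermediate
16 | isobutyryl chloride | CC(C)C(Cl)=O | starting material
17 | (R)-2-hydroxy-2-methylpent-4-en-1-yl 2-methylpropanoate | C=CC[C@@](C)(O)COC(=O)C(C)C | intermediate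
18 | (2R,3E)-6-[(1S,5S)-4-({[tert-butyl(dimethyl)silyl]oxy}methyl)-5-hydroxycyclohex-3-en-1-yl]-2-hydroxy-2-methylhepta-3,6-dien-1-yl 2-methylpropanoate | C=C(C/C=C/[C@@](C)(O)COC(=O)C(C)C)[C@H]1CC=C(CO[Si](C)(C)C(C)(C)C)[C@@H](O)C1 | intermediate
19 | (2R,3E)-2-hydroxy-6-[(1S,5S)-5-hydroxy-4-(hydroxymethyl)cyclohex-3-en-1-yl]-2-methylhepta-3,6-dien-1-yl 2-methylpropanoate | C=C(C/C=C/[C@@](C)(O)COC(=O)C(C)C)[C@H]1CC=C(CO)[C@@H](O)C1 | intermediate
20 | (2R,3E)-2-hydroxy-6-[(1S,5S)-5-hydroxy-4-{[(2-methylpropanoyl)oxy]methyl}cyclohex-3-en-1-yl]-2-methylhepta-3,6-dien-1-yl 2-methylpropanoate (CNP0599657.1) | C=C(C/C=C/[C@@](C)(O)COC(=O)C(C)C)[C@H]1CC=C(COC(=O)C(C)C)[C@@H](O)C1 | target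

## Step count and least certain steps

Total step count: 12. Longest linear sequence: 9 steps (1 → 3 → 7 → 8 → 11 → 12 → 13 → 18 → 19 → 20, i.e. steps 1, 3, 4, 5, 6, 7, 10, 11, 12).

**Step 5 (key step).** The most likely failure is loss of regiocontrol when the seleniranium ion is opened: the Markovnikov preference for the tertiary C1 competes with the 5-exo geometry and would lead to the six-membered lactone. The second risk is syn-elimination toward C7, which would form an enol silyl ether. Fallback: setting out from 8, iodolactonisation under kinetic conditions (I2, KI, NaHCO3, H2O/CH2Cl2, 0 °C) should give the tertiary iodide (1S,4R,5S)-4-({[tert-butyl(dimethyl)silyl]oxy}methyl)-4-iodo-6-oxabicyclo[3.2.1]octan-7-one F1, and dehydroiodination with DBU (toluene, 80 °C) returns to 11. This changes both the electrophile and the elimination mechanism: an anti E2 process needs an antiperiplanar hydrogen, which the ring offers only at C2, since C6 is a bridgehead.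

**Step 10.** The most likely failure is erosion of the branched-to-linear selectivity when the ruthenacycle forms, because the alkyne carbon C8 sits on a secondary ring carbon. The cis C6 hydroxyl may also add to the activated alkyne. Fallback: setting out from 13, stannylcupration (Me3SnCu·SMe2, MeOH, THF, −63 °C) gives the internal vinylstannane (1S,5S)-2-({[tert-butyl(dimethyl)silyl]oxy}methyl)-5-[1-(trimethylstannyl)ethenyl]cyclohex-2-en-1-ol F2. Stille coupling with allyl bromide (Pd2(dba)3, AsPh3, CuI, DMF, 50 °C) gives the skipped diene (1S,5S)-2-({[tert-butyl(dimethyl)silyl]oxy}methyl)-5-(penta-1,4-dien-2-yl)cyclohex-2-en-1-ol F3. In parallel 17 is isomerised with RuHCl(CO)(PPh3)3 (toluene, 80 °C) to the propenyl carbinol (2R,3E)-2-hydroxy-2-methylpent-3-en-1-yl 2-methylpropanoate F4. Cross-metathesis of F3 with F4 (second-generation Hoveyda–Grubbs catalyst, CH2Cl2, 40 °C) returns to 18. Here the position of the branching alkene is fixed by the stannane and the E geometry by the metathesis.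

**Step 12.** The most likely failure is over-acylation at the C6 hydroxyl, or migration of the new ester from C7 to C6, because both are allylic and 1,3-related. Fallback: setting out from 18, the C6 hydroxyl is masked with levulinic acid (DCC, DMAP, CH2Cl2) to give the 6-O-levulinate of 18 F5. HF·pyridine then gives the C7 alcohol F6. Acylation with 16 and pyridine gives the C7 isobutyrate F7, in which no competing reactive hydroxyl remains. Hydrazine acetate (THF/MeOH, rt) removes the levulinate selectively and returns to the target 20.

**Step 7.** The most likely failure is a stalled homologation, because the bridged lactol releases little free aldehyde, and slow epimerisation at C4 during the long exposure to carbonate. Fallback: setting out from 11, aminolysis with Me(MeO)NH·HCl and AlMe3 (CH2Cl2, 0 °C) gives the hydroxy amide (1S,5S)-4-({[tert-butyl(dimethyl)silyl]oxy}methyl)-5-hydroxy-N-methoxy-N-methylcyclohex-3-ene-1-carboxamide F8. Silylation (TESCl, imidazole) gives its C6 triethylsilyl ether F9. Reduction with i-Bu2AlH (−78 °C) gives the aldehyde (1S,5S)-4-({[tert-butyl(dimethyl)silyl]oxy}methyl)-5-[(triethylsilyl)oxy]cyclohex-3-ene-1-carbaldehyde F10, which cannot close to a lactol. Ohira–Bestmann homologation gives the silylated enyne F11, and PPTS in MeOH (0 °C) removes the secondary triethylsilyl group in the presence of the primary tert-butyldimethylsilyl ether and returns to 13.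

**Step 3.** The most likely failure is incomplete facial discrimination, or Lewis acid-induced loss of the silyl ether and oligomerisation of the diene under the stoichiometric aluminium reagent. Fallback: setting out from 3, a catalytic enantioselective Diels–Alder reaction with 2,2,2-trifluoroethyl acrylate, using the diphenylprolinol-derived o-tolyl-oxazaborolidinium triflimide in the antipode that leaves the Re face of the acrylate α-carbon open (CH2Cl2, −20 °C), gives 2,2,2-trifluoroethyl (S)-4-({[tert-butyl(dimethyl)silyl]oxy}methyl)cyclohex-3-ene-1-carboxylate F12. Saponification (LiOH, THF/H2O) returns to 8. Control then comes from the catalyst instead of an auxiliary.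

## Further compounds

F1 | step 5 | (1S,4R,5S)-4-({[tert-butyl(dimethyl)silyl]oxy}methyl)-4-iodo-6-oxabicyclo[3.2.1]octan-7-one | O=C2[C@H]1CC[C@](CO[Si](C)(C)C(C)(C)C)(I)[C@@H](O2)C1
F2 | step 10 | (1S,5S)-2-({[tert-butyl(dimethyl)silyl]oxy}methyl)-5-[1-(trimethylstannyl)ethenyl]cyclohex-2-en-1-ol | C=C([Sn](C)(C)C)[C@H]1CC=C(CO[Si](C)(C)C(C)(C)C)[C@@H](O)C1
F3 | step 10 | (1S,5S)-2-({[tert-butyl(dimethyl)silyl]oxy}methyl)-5-(penta-1,4-dien-2-yl)cyclohex-2-en-1-ol | C=CCC(=C)[C@H]1CC=C(CO[Si](C)(C)C(C)(C)C)[C@@H](O)C1
F4 | step 10 | (2R,3E)-2-hydroxy-2-methylpent-3-en-1-yl 2-methylpropanoate | C/C=C/[C@@](C)(O)COC(=O)C(C)C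
F5 | step 12 | (1S,5S)-2-({[tert-butyl(dimethyl)silyl]oxy}methyl)-5-{(4E,6R)-6-hydroxy-6-methyl-7-[(2-methylpropanoyl)oxy]hepta-1,4-dien-2-yl}cyclohex-2-en-1-yl 4-oxopentanoate | C=C(C/C=C/[C@@](C)(O)COC(=O)C(C)C)[C@H]1CC=C(CO[Si](C)(C)C(C)(C)C)[C@@H](OC(=O)CCC(C)=O)C1
F6 | step 12 | (1S,5S)-2-(hydroxymethyl)-5-{(4E,6R)-6-hydroxy-6-methyl-7-[(2-methylpropanoyl)oxy]hepta-1,4-dien-2-yl}cyclohex-2-en-1-yl 4-oxopentanoate | C=C(C/C=C/[C@@](C)(O)COC(=O)C(C)C)[C@H]1CC=C(CO)[C@@H](OC(=O)CCC(C)=O)C1
F7 | step 12 | (1S,5S)-5-{(4E,6R)-6-hydroxy-6-methyl-7-[(2-methylpropanoyl)oxy]hepta-1,4-dien-2-yl}-2-{[(2-methylpropanoyl)oxy]methyl}cyclohex-2-en-1-yl 4-oxopentanoate | C=C(C/C=C/[C@@](C)(O)COC(=O)C(C)C)[C@H]1CC=C(COC(=O)C(C)C)[C@@H](OC(=O)CCC(C)=O)C1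
F8 | step 7 | (1S,5S)-4-({[tert-butyl(dimethyl)silyl]oxy}methyl)-5-hydroxy-N-methoxy-N-methylcyclohex-3-ene-1-carboxamide | CON(C)C(=O)[C@H]1CC=C(CO[Si](C)(C)C(C)(C)C)[C@@H](O)C1
F9 | step 7 | (1S,5S)-4-({[tert-butyl(dimethyl)silyl]oxy}methyl)-N-methoxy-N-methyl-5-[(triethylsilyl)oxy]cyclohex-3-ene-1-carboxamide | CON(C)C(=O)[C@H]1CC=C(CO[Si](C)(C)C(C)(C)C)[C@@H](O[Si](CC)(CC)CC)C1
F10 | step 7 | (1S,5S)-4-({[tert-butyl(dimethyl)silyl]oxy}methyl)-5-[(triethylsilyl)oxy]cyclohex-3-ene-1-carbaldehyde | O=C[C@H]1CC=C(CO[Si](C)(C)C(C)(C)C)[C@@H](O[Si](CC)(CC)CC)C1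
F11 | step 7 | tert-butyl({(4S,6S)-4-ethynyl-6-[(triethylsilyl)oxy]cyclohex-1-en-1-yl}methoxy)dimethylsilane | C#C[C@H]1CC=C(CO[Si](C)(C)C(C)(C)C)[C@@H](O[Si](CC)(CC)CC)C1
F12 | step 3 | 2,2,2-trifluoroethyl (S)-4-({[tert-butyl(dimethyl)silyl]oxy}methyl)cyclohex-3-ene-1-carboxylate | FC(F)(F)COC(=O)[C@H]1CCC(CO[Si](C)(C)C(C)(C)C)=CC1
A1 | alternative 1 | ethyl (2E,5S,8E)-6-methylidene-5-(2-oxoethyl)-9-[(4R)-2,2,4-trimethyl-1,3-dioxolan-4-yl]nona-2,8-dienoate | C=C(C/C=C/[C@@]1(C)OC(C)(C)OC1)[C@H](CC=O)C/C=C/C(=O)OCC
A2 | alternative 1 | ethyl (4S,6S)-6-hydroxy-4-{(4E)-5-[(4R)-2,2,4-trimethyl-1,3-dioxolan-4-yl]penta-1,4-dien-2-yl}cyclohex-1-ene-1-carboxylate | C=C(C/C=C/[C@@]2(C)OC(C)(C)OC2)[C@H]1CC=C(C(=O)OCC)[C@@H](O)C1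
A3 | alternative 2 | (2E)-6-[(1S,5S)-5-{[tert-butyl(dimethyl)silyl]oxy}-4-({[tert-butyl(dimethyl)silyl]oxy}methyl)cyclohex-3-en-1-yl]-2-methylhepta-2,6-dien-1-ol | C=C(CC/C=C(\C)CO)[C@H]1CC=C(CO[Si](C)(C)C(C)(C)C)[C@@H](O[Si](C)(C)C(C)(C)C)C1
A4 | alternative 2 | [(2S,3S)-3-{3-[(1S,5S)-5-{[tert-butyl(dimethyl)silyl]oxy}-4-({[tert-butyl(dimethyl)silyl]oxy}methyl)cyclohex-3-en-1-yl]but-3-en-1-yl}-2-methyloxiran-2-yl]methanol | C=C(CC[C@@H]1O[C@@]1(C)CO)[C@H]2CC=C(CO[Si](C)(C)C(C)(C)C)[C@@H](O[Si](C)(C)C(C)(C)C)C2
A5 | alternative 3 | tert-butyl acetoacetate | CC(=O)CC(=O)OC(C)(C)C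
A6 | alternative 3 | ethyl (E)-4-oxobut-2-enoate | CCOC(=O)/C=C/C=O
A7 | alternative 3 | ethyl (S)-5-oxocyclohex-3-ene-1-carboxylate | CCOC(=O)[C@H]1CC=CC(=O)C1
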